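**Assumption:** spermidine is used as its commercial free base; N(1) is the nitrogen on the three-carbon arm, N(5) the central nitrogen and N(10) the nitrogen on the four-carbon arm; in each acyl arm C1 is the amide carbonyl, C2 the alpha carbon and C3 the benzylic carbon; each Reactants line names every compound once, and where three molecules of it are built into the product the second and third molecules are entered under "Reagents that add atoms", so that the entries of a step together hold every non-hydrogen atom of its product.

## The problem

The target 6 is spermidine 1 in which every nitrogen carries an (E)-3-(4-hydroxyphenyl)prop-2-enoyl group; it has no ring to close and no stereocentre, so the only stereochemical task is the E geometry of three C2=C3 double bonds. The real difficulty is multiplicity: whatever bond is made must be made three times to completion, at two secondary-amide arms and at the tertiary-amide arm on N(5), the most hindered nitrogen, because mono- and bis-functionalised congeners of a polar triphenol would be hard to separate from 6. The three phenols are free in the target, and in any plan that brings in the arm as an activated p-coumaric acid they compete with nitrogen as nucleophiles, so the acyl donor must be protected, and aryl-ester protecting groups are themselves acyl donors towards the amines of 1. The cinnamamide double bonds isomerise from E to Z in daylight, and a free p-hydroxycinnamic acid loses CO2 to a vinylphenol when heated with base, so the geometry is best created late in a step that gives E by itself. The feature that opens a way round this lies in each arm: C2 is alpha to the amide carbonyl C1, and C3 is the benzylic carbon of a benzene ring whose para oxygen is conjugated with it. Each C2=C3 bond is therefore the retron of a decarboxylative condensation between a malonyl CH2 and 4-hydroxybenzaldehyde 4, and the para-hydroxyl can accept the electrons of the departing carboxylate through a p-quinone methide. Because the three arms are identical, the tris-malonamic acid 3 of spermidine should turn into 6 in one operation, with three molecules of 4 and without any protecting group.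

## Retrosynthesis

**Disconnection 1 (6 to 3 and three molecules of 4).** The three C2=C3 double bonds of 6 are cut at once. Each arm is traced back through the arylidene malonamic acid stage 5 to a carboxyacetyl group on nitrogen, which gives tri-acid 3 and three molecules of 4-hydroxybenzaldehyde 4. Against the neighbouring cut at N–C1 (amide formation), this cut never puts an acyl donor and a free phenol in the same flask, so no protection is needed. Against the cut at C3–aryl, it needs no metal and no polymerisable triacrylamide. Precursor 3 has 28 non-hydrogen atoms, no ring and no alkene, against 43 non-hydrogen atoms, three arenes and three E alkenes in 6; twenty-one of the 34 carbons of 6 arrive in this step. The forward reaction must condense at all three arms, condense faster than a free malonamic acid arm decarboxylates, and give E geometry.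

**Disconnection 2 (3 to 1 and three molecules of 2).** The three N–C(=O) bonds of 3 are cut, giving spermidine 1 and three molecules of Meldrum's acid 2. Against activated malonyl donors that need a coupling agent or a later ester hydrolysis, 2 transfers exactly one malonyl unit per ring and uncovers the free acid in the same event, with a volatile ketone as the only by-product. The malonamic acid formed is not an acyl donor, so no malonamide bridge between two nitrogens can form. Both precursors are commercial, and the forward reaction must acylate N(5) as well as the two primary nitrogens.

## Roads not taken

Alternative 1: the obvious cut at the three N–C1 amide bonds. (E)-p-Coumaric acid A1 would be O-acetylated and chlorinated to (E)-4-acetoxycinnamoyl chloride A2; spermidine 1 would be acylated three times with A2 to the tris-acetate A3, which would then be deacetylated to 6. The acyl donor must carry a protected phenol, otherwise it oligomerises through its own hydroxyl, so this road needs four operations against two. The aryl acetates of A2 and A3 are active esters towards the primary amines of 1, so N-acetyl arms are a built-in side path, and A2 is a better Michael acceptor than a cinnamamide and meets a triamine. The E geometry, bought with A1, must survive acid chloride formation and three further manipulations, whereas the chosen plan creates it in the last step.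

Alternative 2: cut at the three C3–aryl bonds. A threefold Mizoroki–Heck arylation of N(1),N(5),N(10)-triacryloylspermidine A4 with 4-iodophenol A5, catalysed by zerovalent palladium formed from Pd(OAc)2, would give 6. The step count is the same, but A4 is a trifunctional acrylamide cross-linker: it must be made from 1 and acryloyl chloride A6 under conditions in which amines also add conjugately, and it tends to polymerise on concentration. Forcing the third arm to completion invites a second arylation at C3 of arms already arylated, and palladium must be removed from a chelating, polar triamide triphenol. The chosen plan uses no metal and a stable, saturated precursor.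

Alternative 3: the same C2=C3 cut in the phosphonate sense. A threefold Horner–Wadsworth–Emmons reaction of N(1),N(5),N(10)-tris(diethoxyphosphorylacetyl)spermidine A7 with 4-(tert-butyldimethylsilyloxy)benzaldehyde A8 would give the tris-silyl ether A9, which would then be desilylated to 6. The phosphonate anion needs stoichiometric strong base, under which unprotected 4 would sit as its phenoxide, a vinylogous carboxylate and a poor electrophile; protection and a deprotection step follow from that. A7 needs a coupling agent to make, and three equivalents of phosphate are discarded. The carboxyl group of 3 does the same two jobs as the phosphonate (it acidifies C2 and leaves after the double bond is formed), but it comes free with Meldrum's acid 2, works under weak-base catalysis that tolerates free phenols, and leaves as CO2.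

Key step: step 2

## Route

Step 1
Reactants: 1 spermidine (N-(3-aminopropyl)butane-1,4-diamine); 2 Meldrum's acid (2,2-dimethyl-1,3-dioxane-4,6-dione), three molecules for each molecule of 1
Product: 3 N(1),N(5),N(10)-tris(carboxyacetyl)spermidine (each nitrogen bears a C(=O)CH2CO2H group)
Conditions: 2 (3.6 equiv), MeCN, reflux, N2 sweep; evaporate, triturate with CH2Cl2/Et2O
Reagents that add atoms: Meldrum's acid, second molecule, CC1(C)OC(=O)CC(=O)O1 ; Meldrum's acid, third molecule, CC1(C)OC(=O)CC(=O)O1
Why: Three aminolyses of Meldrum's acid (nucleophilic acyl substitution at the cyclic acylal, ring opening and loss of one acetone each), one at each nitrogen of 1, should give one malonamic acid per nitrogen. The acid formed is not an acyl donor, so each nitrogen is acylated once and no bridging malonamide can form; excess 2 and heat drive the hindered N(5), and the N2 sweep carries off acetone before it can condense with unreacted 2.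

Step 2
Reactants: 3 N(1),N(5),N(10)-tris(carboxyacetyl)spermidine; 4 4-hydroxybenzaldehyde, three molecules for each molecule of 3
Product: 6 N(1),N(5),N(10)-tri-(E)-p-coumaroylspermidine (target), via tris(arylidenemalonamic acid) 5 (not isolated)
Conditions: 4 (4.5 equiv), piperidine (0.3 equiv), pyridine, 60 then 90 °C, N2, amber glassware; 1 M HCl/EtOAc, NaHCO3 and NaHSO3 washes; chromatography
Reagents that add atoms: 4-hydroxybenzaldehyde, second molecule, O=Cc1ccc(O)cc1 ; 4-hydroxybenzaldehyde, third molecule, O=Cc1ccc(O)cc1
Why: Threefold Knoevenagel–Doebner (decarboxylative Knoevenagel) condensation: at each of the three arms the malonyl CH2 of 3, acidified by the amide carbonyl and the carboxyl group, condenses under piperidine catalysis (iminium activation of 4) with one molecule of aldehyde 4 and loses water to give the arylidene malonamic acid stage, formally 5. Compound 5 should then lose three molecules of CO2 in hot pyridine, either through its reversible catalyst-bound amine adduct by anti loss of CO2 and amine or, specific to this aryl group, through the p-quinone methide tautomer formed when the para oxygen pushes electron density to C2, whose carboxylate departs as the phenol is restored. The closest known reaction type is the Doebner condensation of a single malonic acid monoamide with a hydroxybenzaldehyde to a hydroxycinnamamide; here it runs three times on arms that are insulated from one another by the three- and four-carbon tethers and so should react independently. No ring is closed and no stereocentre is formed; the one stereochemical element, the alkene geometry, is set in the decarboxylation, where the conformer that keeps the carboxamide away from the ring (no allylic 1,3-strain) leads to E, which is also the thermodynamic isomer under reversible amine addition. The selectivity needed is condensation before decarboxylation at every arm, since an arm that loses CO2 first ends as an N-acetyl group; high concentration, excess 4 and the lower first temperature stage favour the bimolecular condensation over the unimolecular loss. The free phenols should stay spectators because no acyl donor is present, and the three carboxylic acids of 3 buffer the piperidine so that 4 is not held as its unreactive phenoxide. Over-reaction is excluded by the substrate: after loss of CO2 each arm is an amide with no carboxyl left, so the second decarboxylation that turns free p-coumaric acid into a vinylphenol cannot follow. Arms that fail to condense keep a CO2H and should be removed from neutral 6 by the NaHCO3 wash.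

## Compound list

1 | spermidine (N-(3-aminopropyl)butane-1,4-diamine) | NCCCCNCCCN | starting material
2 | Meldrum's acid (2,2-dimethyl-1,3-dioxane-4,6-dione) | CC1(C)OC(=O)CC(=O)O1 | starting material
3 | N(1),N(5),N(10)-tris(carboxyacetyl)spermidine | OC(=O)CC(=O)NCCCCN(CCCNC(=O)CC(=O)O)C(=O)CC(=O)O | intermediate
4 | 4-hydroxybenzaldehyde | O=Cc1ccc(O)cc1 | starting material
5 | N(1),N(5),N(10)-tris[2-carboxy-3-(4-hydroxyphenyl)prop-2-enoyl]spermidine (alkene geometry not defined; both forms converge on 6) | OC(=O)C(=Cc1ccc(O)cc1)C(=O)NCCCCN(CCCNC(=O)C(=Cc1ccc(O)cc1)C(=O)O)C(=O)C(=Cc1ccc(O)cc1)C(=O)O | intermediate (not isolated)
6 | N(1),N(5),N(10)-tri-(E)-p-coumaroylspermidine | O=C(/C=C/c1ccc(O)cc1)NCCCCN(CCCNC(=O)/C=C/c1ccc(O)cc1)C(=O)/C=C/c1ccc(O)cc1 | target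

## Step count and risk

Total step count: 2. Longest linear sequence: 2 steps (1 to 3 to 6). The route has only two steps, so both are assessed rather than the key step and two or more others.

**Step 2 (key step).** The most likely failure is loss of CO2 from a malonamic acid arm before it has condensed, which leaves an N-acetyl arm. With three arms the penalty multiplies, and such neutral by-products are not removed by the bicarbonate wash. The second risk is stalling at the N(5) arm, where the arylidene stage of a tertiary amide suffers allylic 1,3-strain. The third is slow condensation if the aldehyde is held as its phenoxide.

Fallback: this sets out from 1 and comes back to the route at 6. It gives up C=C bond formation and forms the three amide bonds with an acyl donor that tolerates its own free phenol. Commercial (E)-p-coumaric acid would be converted with N-hydroxysuccinimide and DCC in THF into N-succinimidyl (E)-4-hydroxycinnamate F1. Spermidine 1 would then be treated with F1 (3.6 equiv) and Et3N in DMF, at room temperature for the primary nitrogens and with warming for N(5), to give 6 directly. Any phenolic ester formed by over-acylation would be cleaved by a brief K2CO3/MeOH treatment. The E alkenes are bought, not made, and light must be excluded.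

**Step 1.** The most likely failure is incomplete acylation at N(5). Once the two primary nitrogens carry carboxylic acids, the remaining secondary amine is held as an internal ammonium carboxylate, and partly acylated zwitterions may leave solution. Isolation of a water-soluble tri-acid free of excess 2 is the second concern.

Fallback: this sets out from 1 and comes back to the route at 3. Spermidine 1 would be coupled with commercial mono-tert-butyl malonate (3.5 equiv) using DIC and HOBt in CH2Cl2. The product, N(1),N(5),N(10)-tris(3-tert-butoxy-3-oxopropanoyl)spermidine F2, is a neutral triester that can be purified on silica. Treatment with TFA in CH2Cl2 at room temperature should remove the three tert-butyl groups and leave 3 after evaporation, with no aqueous work-up.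

## Further compounds

F1 | step 2 | N-succinimidyl (E)-4-hydroxycinnamate | O=C(/C=C/c1ccc(O)cc1)ON1C(=O)CCC1=O
F2 | step 1 | N(1),N(5),N(10)-tris(3-tert-butoxy-3-oxopropanoyl)spermidine | CC(C)(C)OC(=O)CC(=O)NCCCCN(CCCNC(=O)CC(=O)OC(C)(C)C)C(=O)CC(=O)OC(C)(C)C
A1 | alternative 1 | (E)-p-coumaric acid | OC(=O)/C=C/c1ccc(O)cc1
A2 | alternative 1 | (E)-4-acetoxycinnamoyl chloride | CC(=O)Oc1ccc(/C=C/C(=O)Cl)cc1
A3 | alternative 1 | N(1),N(5),N(10)-tris[(E)-4-acetoxycinnamoyl]spermidine | CC(=O)Oc1ccc(/C=C/C(=O)NCCCCN(CCCNC(=O)/C=C/c2ccc(OC(C)=O)cc2)C(=O)/C=C/c2ccc(OC(C)=O)cc2)cc1
A4 | alternative 2 | N(1),N(5),N(10)-triacryloylspermidine | C=CC(=O)NCCCCN(CCCNC(=O)C=C)C(=O)C=C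
A5 | alternative 2 | 4-iodophenol | Oc1ccc(I)cc1
A6 | alternative 2 | acryloyl chloride | C=CC(=O)Cl
A7 | alternative 3 | N(1),N(5),N(10)-tris(diethoxyphosphorylacetyl)spermidine | CCOP(=O)(OCC)CC(=O)NCCCCN(CCCNC(=O)CP(=O)(OCC)OCC)C(=O)CP(=O)(OCC)OCC
A8 | alternative 3 | 4-(tert-butyldimethylsilyloxy)benzaldehyde | CC(C)(C)[Si](C)(C)Oc1ccc(C=O)cc1
A9 | alternative 3 | N(1),N(5),N(10)-tris[(E)-4-(tert-butyldimethylsilyloxy)cinnamoyl]spermidine | CC(C)(C)[Si](C)(C)Oc1ccc(/C=C/C(=O)NCCCCN(CCCNC(=O)/C=C/c2ccc(O[Si](C)(C)C(C)(C)C)cc2)C(=O)/C=C/c2ccc(O[Si](C)(C)C(C)(C)C)cc2)cc1
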